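A direct plan would build each benzopyran on its own and join the two last.
A para-bromophenoxide would be C-prenylated at its ortho carbon, O-alkylated with a tertiary propargylic chloride, rearranged at 185 °C to the bromochromene and borylated to boronate A1.
A second bromophenol, carried as its mono-methoxymethyl ether, would pass through the same etherification and rearrangement to bromochromene A2; Suzuki coupling of A1 with A2 would give the protected bichromene A3, and acid would then free the phenol.
Its weakest points would be three.
(a) The ortho C-alkylation of an ambident sodium phenoxide with the prenyl halide: O-alkylation, double alkylation and chroman formation would compete, and the step opens the longest sequence.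
(b) The propargylic etherification followed by a 185 °C Claisen rearrangement, run twice in parallel: with acetal protection, bromination and borylation, most of the ten steps would go into two identical pyran rings and two coupling handles.
(c) The acid cleavage of the acetal as the very last step: the finished material, with two acid-labile 2,2-dimethyl-2H-chromenes and a prenyl group, would meet the reagent class it tolerates least.

Locants: ring A is the 8-hydroxychromene unit (O1, C2 to C8a), ring B the 8'-prenylchromene unit (primed), joined C6–C6'; open precursors keep these locants.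
The retrosynthesis cuts C4–C4a, O1–C2, C4'–C4a' and O1'–C2' at once, back to two molecules of 3-methylbut-2-enal and a non-fused biphenyltriol; then C6–C6', back to two bought benzene rings; the prenyl group is traced to an allyl group placed by Claisen rearrangement.
Ring order: the benzene rings are joined first and both pyran rings arise together in the last step, which gives the target itself, so no compound before the target holds a benzopyran.
Enabling feature: both pyran rings are the same C5 unit (C2 with its methyls, C3, C4) bridging a phenol oxygen and its ortho carbon; both oxygens lie para to C6–C6', and each has one open ortho C–H (C4a, C4a'), because C8' carries the prenyl group and C8 the hydroxyl.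
No phenoxide C-alkylation occurs (allyl ether, [3,3] shift and cross-metathesis instead), the pyran rings are made once and not in two parallel sequences, and there is no protecting group and hence no acid step on the finished bichromene.

Key step: step 5

Remark: the target has no stereocentre, and the C6–C6' axis, flanked by four ortho hydrogens, rotates freely, so no stereocontrol is needed anywhere.

Step 1
Reactants: 1 4-bromophenol; 2 allyl bromide (3-bromoprop-1-ene)
Product: 3 1-bromo-4-(prop-2-en-1-yloxy)benzene
Conditions: 2 (1.2 equiv), K2CO3 (1.5 equiv), acetone, reflux, 6 h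
Reagents that add atoms: none
Why: Williamson ether synthesis: in acetone the potassium phenoxide is alkylated on oxygen by SN2 displacement at the unhindered primary allylic carbon, the aryl bromide is inert, and no stereocentre is formed.

Step 2
Reactants: 3 1-bromo-4-(prop-2-en-1-yloxy)benzene
Product: 5 4-bromo-2-(prop-2-en-1-yl)phenol, via allyl dienone 4 (not isolated)
Conditions: PhNEt2, 200 °C, 4 h, argon
Reagents that add atoms: none
Why: Aromatic Claisen rearrangement: the concerted [3,3] shift moves the allyl group to one of the two equivalent ortho carbons (the para carbon is blocked by bromine), and dienone 4 tautomerises to the phenol, its single stereocentre being lost, so that 5 has none.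

Step 3
Reactants: 5 4-bromo-2-(prop-2-en-1-yl)phenol; 6 2-methylbut-2-ene
Product: 7 4-bromo-2-(3-methylbut-2-en-1-yl)phenol
Conditions: 6 (co-solvent, ca. 30 equiv), second-generation Grubbs catalyst (2 mol %), CH2Cl2, 35 °C, sealed vessel, 12 h
Reagents that add atoms: none
Why: Olefin cross-metathesis: the ruthenium alkylidene exchanges the terminal CH2 of the allyl group for the isopropylidene end of the excess 2-methylbut-2-ene with loss of propene, the trisubstituted product alkene no longer re-enters the cycle, phenol and aryl bromide are tolerated, and the new alkene bears two identical methyls so that no alkene geometry or stereocentre arises.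

Step 4
Reactants: 7 4-bromo-2-(3-methylbut-2-en-1-yl)phenol; 8 4-bromobenzene-1,2-diol (4-bromocatechol)
Product: 10 3'-(3-methylbut-2-en-1-yl)-[1,1'-biphenyl]-3,4,4'-triol, via arylboronate 9 (not isolated)
Conditions: 7, B2pin2 (1.1 equiv), Pd(dppf)Cl2 (3 mol %), KOAc (3 equiv), degassed 1,4-dioxane, 90 °C, 3 h; then 8 (1.2 equiv), Pd(OAc)2 (2 mol %), SPhos (4 mol %), degassed aq K3PO4 (5 equiv), 90 °C, 6 h; aq citric acid work-up under argon
Reagents that add atoms: none
Why: One-pot Miyaura borylation and Suzuki–Miyaura coupling: oxidative addition of 7 to zerovalent palladium, acetate-assisted transmetalation from B2pin2 and reductive elimination give 9, which after addition of aqueous phosphate transmetalates onto the arylpalladium bromide formed from 8 and gives the biaryl by reductive elimination, both reacting carbons being flanked only by hydrogen, the phenols travelling as phenoxides under exclusion of air, and the new axis being freely rotating and not stereogenic.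

Step 5
Reactants: 10 3'-(3-methylbut-2-en-1-yl)-[1,1'-biphenyl]-3,4,4'-triol; 11 3-methylbut-2-enal (two molecules are consumed, one for each pyran ring)
Product: 14 2,2,2',2'-tetramethyl-8'-(3-methylbut-2-en-1-yl)-2H,2'H-[6,6'-bichromen]-8-ol (target), via bis(hydroxyalkyl) adduct 12 (not isolated), via bis(quinone methide) 13 (not isolated)
Conditions: 10, Ti(OEt)4 (1.0 equiv), toluene, 80 °C, EtOH distilled off; then 11 (2.5 equiv, added over 2 h), reflux, 12 h, argon; aq potassium sodium tartrate work-up
Reagents that add atoms: 3-methylbut-2-enal (the second molecule of 11, which builds the second pyran ring), CC(C)=CC=O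
Why: Proposed new method: ligand exchange should turn the three hydroxyls of 10 into titanium aryloxides, and the two aryloxide oxygens para to the biaryl bond should each deliver one titanium-bound molecule of 11 to their own ortho carbon through a six-membered transition state (ortho-specific 1,2-addition, the stage drawn as 12), after which loss of the titanium-bound benzylic oxygen gives the vinyl ortho-quinone methides of 13 and a thermal oxa-6π electrocyclisation forms O1–C2 and O1'–C2', so that one molecule of 10 and two molecules of 11 give 14 and two molecules of water. The closest known reaction type is the condensation of titanium phenoxides (or phenol/PhB(OH)2 adducts) of monohydric phenols with 3-methylbut-2-enal to 2,2-dimethyl-2H-chromenes; what is not precedented is its use on a free catechol ring and twice in one flask. Each pyran ring is closed in the same mode, an intermolecular C4–C4a bond formation followed by a 6π ring closure at oxygen (a formal [3+3] annulation), the rings reacting independently, so that 12 and 13 show both rings at the same stage. No stereocentre has to be controlled, since the carbinol centres of 12 are lost on elimination and 14 is achiral. The selectivity needed is the choice of ortho carbon: in ring B the aryloxide has only C4a' open (C8' carries the prenyl group), and in ring A the oxygen para to the biaryl bond has the unhindered C4a, whereas the C8 oxygen could deliver only to C7, wedged between that oxygen and the C6 aryl group, a position that metal-templated ortho-functionalisation of 3-substituted phenols avoids, which also keeps the 8-hydroxyl from a further annulation when 11 is kept to a small excess over the two molecules required. Chelation of the catecholate to one titanium centre is the main doubt, but bridging aryloxide oxygens in titanium aggregates still place a second metal above C4a, the para carbons of O1 and O1' are the blocked C6 and C6', and C5, para to the C8 oxygen, is not reached by an ortho-delivering metal.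

**Compound list**
1 | 4-bromophenol | Oc1ccc(Br)cc1 | starting material
2 | allyl bromide (3-bromoprop-1-ene) | C=CCBr | starting material
3 | 1-bromo-4-(prop-2-en-1-yloxy)benzene | C=CCOc1ccc(Br)cc1 | intermediate
4 | 4-bromo-6-(prop-2-en-1-yl)cyclohexa-2,4-dien-1-one (racemic, in flask, step 2) | O=C1C=CC(Br)=CC1CC=C | intermediate
5 | 4-bromo-2-(prop-2-en-1-yl)phenol | C=CCc1cc(Br)ccc1O | intermediate
6 | 2-methylbut-2-ene | CC=C(C)C | starting material
7 | 4-bromo-2-(3-methylbut-2-en-1-yl)phenol | CC(C)=CCc1cc(Br)ccc1O | intermediate
8 | 4-bromobenzene-1,2-diol (4-bromocatechol) | Oc1ccc(Br)cc1O | starting material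
9 | 2-(3-methylbut-2-en-1-yl)-4-(4,4,5,5-tetramethyl-1,3,2-dioxaborolan-2-yl)phenol (in flask, step 4) | CC(C)=CCc1cc(B2OC(C)(C)C(C)(C)O2)ccc1O | intermediate
10 | 3'-(3-methylbut-2-en-1-yl)-[1,1'-biphenyl]-3,4,4'-triol | CC(C)=CCc1cc(-c2ccc(O)c(O)c2)ccc1O | intermediate
11 | 3-methylbut-2-enal | CC(C)=CC=O | starting material
12 | 5,5'-bis(1-hydroxy-3-methylbut-2-en-1-yl)-3'-(3-methylbut-2-en-1-yl)-[1,1'-biphenyl]-3,4,4'-triol (mixture of diastereomers, in flask, step 5) | CC(C)=CCc1cc(-c2cc(O)c(O)c(C(O)C=C(C)C)c2)cc(C(O)C=C(C)C)c1O | intermediate
13 | (6Z)-4-[(3Z)-5-hydroxy-3-(3-methylbut-2-en-1-ylidene)-4-oxocyclohexa-1,5-dien-1-yl]-6-(3-methylbut-2-en-1-ylidene)-2-(3-methylbut-2-en-1-yl)cyclohexa-2,4-dien-1-one (in flask, step 5) | CC(C)=CCC1=CC(C2=C/C(=C/C=C(C)C)C(=O)C(O)=C2)=C/C(=C/C=C(C)C)C1=O | intermediate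
14 | 2,2,2',2'-tetramethyl-8'-(3-methylbut-2-en-1-yl)-2H,2'H-[6,6'-bichromen]-8-ol (CNP0158232.0) | CC(C)=CCc1cc(-c2cc(O)c3c(c2)C=CC(C)(C)O3)cc2c1OC(C)(C)C=C2 | target

Total step count: 5. Longest linear sequence: 5 (steps 1 to 5; the route is linear).

**Steps most likely to fail**

Step 5 (labelled step). Ring A may fail to react if both of its oxygens chelate one titanium centre or if the triol cross-links into an insoluble titanium aryloxide network. Delivery from the C8 oxygen to C7, a further annulation there, and aldol self-condensation or hydride reduction of 11 are further risks. The fallback uses known chemistry, sets out from 7 and returns at 14. Suzuki–Miyaura coupling of 7 with commercial 2-methoxy-4-(4,4,5,5-tetramethyl-1,3,2-dioxaborolan-2-yl)phenol (Pd(dppf)Cl2, aq K2CO3, 1,4-dioxane, 85 °C) should give 3-methoxy-3'-(3-methylbut-2-en-1-yl)-[1,1'-biphenyl]-4,4'-diol F1. In F1 the catechol is masked as a guaiacol and each phenol has exactly one free ortho carbon. The twofold condensation with two molecules of 11 under the conditions established for monohydric phenols (PhB(OH)2, cat. propionic acid, toluene, reflux with water separation) should give 8-methoxy-2,2,2',2'-tetramethyl-8'-(3-methylbut-2-en-1-yl)-2H,2'H-6,6'-bichromene F2. Nucleophilic O-demethylation with NaSEt in DMF at 130 °C (base only, no acid) should then give 14. The price is one more step and a deprotection on the finished skeleton.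

Step 4. Binding of the catecholate to the arylpalladium intermediate or to boron may slow transmetalation. Oxidative addition into the electron-rich bromocatecholate may be slow, the catecholate may be oxidised by traces of air, and 9 may protodeboronate. The fallback sets out from 5 and returns at 10; it joins the rings before the prenyl group exists and carries the catechol as its dimethyl ether. Suzuki–Miyaura coupling of 5 with commercial (3,4-dimethoxyphenyl)boronic acid (Pd(dppf)Cl2, aq K2CO3, 1,4-dioxane, 85 °C) should give 3',4'-dimethoxy-3-(prop-2-en-1-yl)-[1,1'-biphenyl]-4-ol F3. BBr3 in CH2Cl2 at −78 to 0 °C should cleave both methyl ethers to 3'-(prop-2-en-1-yl)-[1,1'-biphenyl]-3,4,4'-triol F4. A terminal allyl group next to a phenol should survive this Lewis acid, whereas a prenyl group would cyclise to the chroman, which is why the order is changed. Cross-metathesis of F4 with 6 under the conditions of step 3 should give 10.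

Step 3. Ruthenium hydride species may move the allyl double bond into conjugation with the ring, exchange may stop at the but-2-enyl stage, or the phenol may arrest the catalyst. The fallback sets out from 1 and returns at 7; it replaces steps 1 to 3 and uses no metathesis. O-alkylation of 1 with 3-chloro-3-methylbut-1-yne (DBU, cat. CuCl2, MeCN, 0 °C) should give 1-bromo-4-[(2-methylbut-3-yn-2-yl)oxy]benzene F5. Semi-hydrogenation (H2, Pd/CaCO3 poisoned with Pb(OAc)2, quinoline, EtOAc) should give 1-bromo-4-[(2-methylbut-3-en-2-yl)oxy]benzene F6. Aromatic Claisen rearrangement of this 1,1-dimethylallyl ether (PhNEt2, 140 °C) should deliver the prenyl group to the ortho carbon with allylic inversion and give 7.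

**Further compounds**
F1 | step 5 | 3-methoxy-3'-(3-methylbut-2-en-1-yl)-[1,1'-biphenyl]-4,4'-diol | CC(C)=CCc1cc(-c2ccc(O)c(OC)c2)ccc1O
F2 | step 5 | 8-methoxy-2,2,2',2'-tetramethyl-8'-(3-methylbut-2-en-1-yl)-2H,2'H-6,6'-bichromene | CC(C)=CCc1cc(-c2cc(OC)c3c(c2)C=CC(C)(C)O3)cc2c1OC(C)(C)C=C2
F3 | step 4 | 3',4'-dimethoxy-3-(prop-2-en-1-yl)-[1,1'-biphenyl]-4-ol | C=CCc1cc(-c2ccc(OC)c(OC)c2)ccc1O
F4 | step 4 | 3'-(prop-2-en-1-yl)-[1,1'-biphenyl]-3,4,4'-triol | C=CCc1cc(-c2ccc(O)c(O)c2)ccc1O
F5 | step 3 | 1-bromo-4-[(2-methylbut-3-yn-2-yl)oxy]benzene | C#CC(C)(C)Oc1ccc(Br)cc1
F6 | step 3 | 1-bromo-4-[(2-methylbut-3-en-2-yl)oxy]benzene | C=CC(C)(C)Oc1ccc(Br)cc1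
A1 | direct plan | 2-[2,2-dimethyl-8-(3-methylbut-2-en-1-yl)-2H-chromen-6-yl]-4,4,5,5-tetramethyl-1,3,2-dioxaborolane | CC(C)=CCc1cc(B3OC(C)(C)C(C)(C)O3)cc2c1OC(C)(C)C=C2
A2 | direct plan | 6-bromo-8-(methoxymethoxy)-2,2-dimethyl-2H-chromene | COCOc1cc(Br)cc2c1OC(C)(C)C=C2
A3 | direct plan | 8-(methoxymethoxy)-2,2,2',2'-tetramethyl-8'-(3-methylbut-2-en-1-yl)-2H,2'H-6,6'-bichromene | CC(C)=CCc1cc(-c2cc(OCOC)c3c(c2)C=CC(C)(C)O3)cc2c1OC(C)(C)C=C2
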